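## Structural features

The target is a 14-membered carbocycle of the cembrane type, numbered here from the acetoxy carbon C1 round the ring: E-olefin C2=C3 (methyl on C3), methylenes C4 and C5, branch point C6 carrying the 2-hydroxypropan-2-yl group (carbinol carbon C15), C7, Z-olefin C8=C9 (methyl on C9), C10, C11, the oxirane carbons C12 (H) and C13 (methyl), and C14, which returns to C1. The ring is fused at C12–C13 to a cis trisubstituted epoxide, the epoxide of a Z-olefin, so two of the three trisubstituted units are Z and one is E. The stereocentres are C1 (S), C6 (R), C12 (S) and C13 (R): C12 and C13 are adjacent, C13 and C1 are separated only by C14 with their oxygens 1,3-syn, and C6 lies at least five bonds from the other three, so it cannot be set by relay. Fragile groups are the epoxide (acid, Lewis acid, strong hydride), the allylic acetate (base, reductants), the tertiary alcohol and the Z-olefin (isomerisation). The real difficulties are the independent control of C6 and of the C1/C12/C13 triad, two Z-trisubstituted units, and closure of an all-carbon 14-membered ring. The key step uses the ring bond C4–C5: C4 is the allylic methylene of the E-C2=C3 unit and can serve as a primary allylic electrophile, while C5 is a plain methylene beside C6 with no stereocentre and no β-leaving group, so a removable sulfonyl group on C5 makes it the nucleophile.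

## Logic of the disconnections

36 to 35: the acetyl C–O bond at C1 is cut last, because an allylic acetate would not survive amide base, amalgam or fluoride. The forward step must acylate the secondary allylic hydroxyl and leave the tertiary C15 hydroxyl, which steric hindrance secures.

35 to 34: both O–Si bonds (C1 and C15) are cut together, so one fluoride operation frees both hydroxyls. The epoxide must tolerate fluoride and the alkoxides formed.

34 to 33: a phenylsulfonyl group is added back on C5 (forward: C5–S cleavage). C5 is not allylic, so reductive removal cannot move a double bond; the forward step must spare the epoxide and the allylic silyl ether.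

33 to 32: the ring bond C4–C5 is cut. This opens the ring to a linear chain that already holds all four stereocentres, both olefins and the epoxide, with a C5 sulfone as latent nucleophile and a C4 allylic bromide as electrophile. The forward step demands SN2 over SN2′ and ring closure over dimerisation. A centre-by-centre check shows 32 and 33 carry C1 (S), C6 (R), C12 (S), C13 (R), 2E and 8Z, consistent with 36, so their skeletons need no correction.

32 to 30, 29, then 26 and 27: the C4–Br bond is traced to a C4 alcohol and ester, and the C2=C3 double bond is cut (Wittig). This removes C3, C4 and the C3 methyl in one piece and fixes the E geometry before the ring is closed; the α-silyloxy aldehyde 28 must not epimerise.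

26 to 25, 24 and 23: the protecting-group changes are undone and the two epoxide C–O bonds are cut. At 23 the C1 hydroxyl is homoallylic to C12=C13 and C2 is still sp3, so a metal-bound peroxide reaches only that olefin and C1 controls two new stereocentres. The forward step needs facial selectivity from a chair-like transition state, no reaction at C8=C9, and a masked C15 oxygen.

23 to 22, 21, then 20 and 10: the C10–C11 bond is cut between two allylic methylenes, restoring a phenylsulfonyl group on C11 and the sulfide oxidation level at C5. This splits the chain into two fragments of similar size. The forward steps need α-alkylation of the allyl sulfone, hydride delivery to C11 and not C13, and retention of both Z geometries.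

10 to 8, 7, 6, 4, 3, 2 and 1: C10–Br and C5–S are traced to oxygen functions and the C5–C10 bond is reconnected, giving a six-membered ring. Compound 1 then supplies C6 with the right configuration, the C9 methyl and the Z-C8=C9 geometry (a ring cis-olefin), and its isopropenyl group becomes C15. The forward sequence needs regioselective α′-oxidation and a cleavage that leaves C6 untouched.

20 to 17, 16, 14, then 12 and 13, and 12 to 11: the C11–S bond, the lactone C–O bond, the C13–CH3 bond and the C13–C14 bond are cut. The six-membered lactone 16 locks the Z geometry of C12=C13, and C1 comes from a chiral-pool epoxide. The forward steps need syn-carbocupration and epoxide opening at the unsubstituted carbon.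

## Other disconnections considered

Alternative 1: The cut is through the C2=C3 olefin, taken back to a ring alkyne C2≡C3 lacking the C3 methyl (A1) and then to the acyclic diyne A2, with methyl-capped alkynes on C1 and on C4. Forward, ring-closing alkyne metathesis of A2 with Mo(≡CC6H4OMe)(OSiPh3)3 would form C2≡C3 and the 14-membered ring with loss of 2-butyne.
- In its favour: the closure is catalytic, neutral and tolerant of ethers, silyl ethers and olefins, needs less dilution than a carbanion alkylation, and no sulfone has to be installed and removed. On these points it is better than the chosen plan. The alkyne is also inert in a hydroxyl-directed epoxidation, which equals the chosen plan's device of keeping C2 sp3 at that stage.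
- Against it here: A1 lacks both the C3 methyl and the epoxide. The methyl must go to the alkyne carbon remote from the C1 oxygen; hydroxyl-directed trans-hydrostannation would place the metal on C2, and distal trans-hydrosilylation with [Cp*Ru(MeCN)3]PF6 must be followed by iododesilylation and a methyl cross-coupling in the presence of an epoxide and two trisubstituted olefins. The epoxidation would run on the macrocycle, where facial control depends on ring conformation and on a slim alkynyl group beside the carbinol.
- Comparison: structurally both plans need the same Z,Z chain (equal); mechanistically metathesis is milder than a potassium carbanion; in step economy about six operations follow A1 against three after 33, all on macrocyclic material.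

Alternative 2: The cut is the C3–C4 bond, leading to the acyclic precursor A4 with a vinyl group (C4=C5) on C6 and an E-alkenyl iodide at C3. Forward, 9-BBN would hydroborate the vinyl group and the C4 borane would couple intramolecularly with the iodide under Pd(dppf)Cl2 to give the bis(triethylsilyl) ether A3.
- In its favour: A3 is two steps from the target instead of three, C5 needs only a methylenation instead of sulfur introduction, oxidation and removal, and the closure uses mild base; on these three points it is better than the chosen plan. The carvone-derived fragment and the need to have the epoxide in place before cyclisation are the same (equal).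
- Against it here: the α-branched, β-silyloxy C5 aldehyde would have to survive a basic methylenation. The E-iodoalkene bearing the methyl group next to the C1 silyloxy centre needs a regio- and syn-selective hydrometalation–iodination of a methyl alkyne, less certain than a stabilised Wittig reaction. Macrocyclic B-alkyl Suzuki couplings compete with protodeboronation and intermolecular coupling.
- Comparison: both closures are stereoretentive at the E-olefin and both need dilution (equal); the overall step count would be similar; the chosen plan uses the more predictable route to the E-C2=C3 unit.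

Alternative 3: The cut is the C14–C1 bond, giving the acyclic ynal A6 with a trimethylsilyl group on C12 and an exocyclic methylene (C14) on C13. Forward, BF3·OEt2 would activate the C1 aldehyde and the allylsilane would attack through C14 (SE2′), forming C14–C1, moving the olefin to C12=C13 and closing the ring to the propargylic alcohol A5.
- In its favour: one event would form a skeletal bond, the ring and the C12=C13 olefin, with no sulfone and no protecting group on C1; this is better than the chosen ring closure, which forms a bond but no other structural element.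
- Against it here: C1 would arise as both epimers and need oxidation and asymmetric reduction on the macrocycle. The Z geometry of the new olefin would rest on the conformation about C12–C13 in a macrocyclic transition state, whereas the chosen plan locks it in a lactone beforehand. A5 still lacks the C3 methyl and the epoxide, with the same regiochemical problem as in Alternative 1, and the Lewis acid meets a tertiary silyl ether and an allylsilane prone to protodesilylation.
- Comparison: the carvone-derived half is common to both (equal); six or more operations would follow the ring closure, against three in the chosen plan.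

Key step: step 22

Remark: anionic or metal-bound species that exist only in solution (enolates, sulfonyl carbanions, cuprates, π-allyl complexes) are not numbered; covalent intermediates carried on without isolation are numbered.

## Route

Step 1
Reactants: 1 (S)-(+)-carvone
Product: 2 (5S)-5-(2-hydroxypropan-2-yl)-2-methylcyclohex-2-en-1-one
Conditions: 50% aq. H2SO4, 0 °C
Reagents that add atoms: water, O
Why: Acid-catalysed Markovnikov hydration of the electron-rich 1,1-disubstituted olefin through its tertiary cation; the protonated enone does not add water at 0 °C and the ring stereocentre (future C6) is untouched.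

Step 2
Reactants: 2 (5S)-5-(2-hydroxypropan-2-yl)-2-methylcyclohex-2-en-1-one
Product: 3 (5S)-2-methyl-5-[2-(triethylsilyloxy)propan-2-yl]cyclohex-2-en-1-one
Conditions: Et3SiOTf, 2,6-lutidine, CH2Cl2, −78 → 0 °C
Reagents that add atoms: triethylsilyl trifluoromethanesulfonate, CC[Si](CC)(CC)OS(=O)(=O)C(F)(F)F
Why: Silylation of a tertiary alcohol needs the silyl triflate; the ether keeps the C15 oxygen from acting as a base or as a directing group (it would be bishomoallylic to C8=C9 in the later epoxidation).

Step 3
Reactants: 3 (5S)-2-methyl-5-[2-(triethylsilyloxy)propan-2-yl]cyclohex-2-en-1-one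
Product: 4 (5S)-6-hydroxy-2-methyl-5-[2-(triethylsilyloxy)propan-2-yl]cyclohex-2-en-1-one (both C6 epimers)
Conditions: KN(SiMe3)2, THF, −78 °C; then 2-(phenylsulfonyl)-3-phenyloxaziridine, −78 °C
Reagents that add atoms: 2-(phenylsulfonyl)-3-phenyloxaziridine, O=S(=O)(c1ccccc1)N1OC1c1ccccc1
Why: Kinetic deprotonation at the α′ methylene (future C5) gives the cross-conjugated potassium enolate, which the N-sulfonyloxaziridine hydroxylates (Davis oxidation); the configuration of the new carbinol is irrelevant because that carbon becomes CH2.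

Step 4
Reactants: 4 (5S)-6-hydroxy-2-methyl-5-[2-(triethylsilyloxy)propan-2-yl]cyclohex-2-en-1-one
Product: 6 methyl (2Z,5S)-5-(hydroxymethyl)-2,6-dimethyl-6-(triethylsilyloxy)hept-2-enoate, via C5 aldehyde ester 5 (not isolated)
Conditions: Pb(OAc)4, MeOH–PhH, 0 °C; then NaBH4, −20 °C
Reagents that add atoms: methanol, CO
Why: Pb(OAc)4 cleaves the α-ketol as its methanol hemiketal (Criegee-type cleavage), so the ketone carbon becomes the C10 methyl ester, the carbinol carbon the C5 aldehyde, and the ring cis-olefin the open-chain Z-C8=C9; immediate NaBH4 reduction of the aldehyde alone forestalls epimerisation at C6 and β-elimination of the silyloxy group.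

Step 5
Reactants: 6 methyl (2Z,5S)-5-(hydroxymethyl)-2,6-dimethyl-6-(triethylsilyloxy)hept-2-enoate
Product: 7 methyl (2Z,5R)-2,6-dimethyl-5-[(phenylsulfanyl)methyl]-6-(triethylsilyloxy)hept-2-enoate
Conditions: PhSSPh, PBu3, pyridine, rt
Reagents that add atoms: diphenyl disulfide, c1ccc(SSc2ccccc2)cc1
Why: Hata thioetherification (alkoxyphosphonium displaced by thiolate, SN2 at primary C5) brings in sulfur at the sulfide level, which has no acidic α-protons during the later carbanion coupling; the descriptor at C6 changes by priority only.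

Step 6
Reactants: 7 methyl (2Z,5R)-2,6-dimethyl-5-[(phenylsulfanyl)methyl]-6-(triethylsilyloxy)hept-2-enoate
Product: 8 (2Z,5R)-2,6-dimethyl-5-[(phenylsulfanyl)methyl]-6-(triethylsilyloxy)hept-2-en-1-ol
Conditions: iBu2AlH, CH2Cl2, −78 °C
Reagents that add atoms: none
Why: 1,2-Reduction of the conjugated ester by the aluminium hydride at low temperature gives the Z-allylic alcohol without touching the olefin geometry.

Step 7
Reactants: 8 (2Z,5R)-2,6-dimethyl-5-[(phenylsulfanyl)methyl]-6-(triethylsilyloxy)hept-2-en-1-ol
Product: 10 (2Z,5R)-1-bromo-2,6-dimethyl-5-[(phenylsulfanyl)methyl]-6-(triethylsilyloxy)hept-2-ene, via allylic mesylate 9 (not isolated)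
Conditions: MsCl, Et3N, THF, −40 °C; then LiBr, 0 °C
Reagents that add atoms: lithium bromide, [Li+].[Br-]
Why: Mesylation and Finkelstein-type SN2 displacement at the primary allylic carbon C10 proceed without allylic shift or loss of the Z geometry; the bromide is used at once.

Step 8
Reactants: 11 (R)-glycidol
Product: 12 (2S)-2-{[(4-methoxybenzyl)oxy]methyl}oxirane
Conditions: NaH, 4-MeOC6H4CH2Cl, Bu4NI (cat.), DMF, 0 °C
Reagents that add atoms: 4-methoxybenzyl chloride, COc1ccc(CCl)cc1
Why: Williamson etherification of the sodium alkoxide; the Payne rearrangement of glycidol is degenerate and returns the same enantiomer, so the centre (future C1) is kept and the descriptor changes from R to S by priority only.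

Step 9
Reactants: 12 (2S)-2-{[(4-methoxybenzyl)oxy]methyl}oxirane; 13 ethyl propiolate
Product: 14 ethyl (5S)-5-hydroxy-6-[(4-methoxybenzyl)oxy]hex-2-ynoate
Conditions: 13, n-BuLi, THF, −78 °C; BF3·OEt2; then 12, −78 °C
Reagents that add atoms: none
Why: Yamaguchi–Hirao alkynylation: the lithium acetylide, with BF3 activation, opens the epoxide at its unsubstituted carbon (future C14), forming C13–C14 and leaving the carbinol centre C1 untouched.

Step 10
Reactants: 14 ethyl (5S)-5-hydroxy-6-[(4-methoxybenzyl)oxy]hex-2-ynoate
Product: 16 (6S)-6-{[(4-methoxybenzyl)oxy]methyl}-4-methyl-5,6-dihydro-2H-pyran-2-one, via Z-hydroxy enoate 15 (not isolated)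
Conditions: Me2CuLi (MeLi, CuI), THF, −78 °C; NH4Cl aq.; then PPTS (cat.), CH2Cl2, rt
Reagents that add atoms: lithium dimethylcuprate, [Li+].C[Cu-]C
Why: Syn-carbocupration of the ynoate puts the methyl on C13 cis to the hydrogen on C12, giving the Z-enoate whose C1 hydroxyl is held cis to the ester and closes the six-membered lactone; lactonisation fixes the Z geometry of C12=C13 and leaves any E-isomer behind.

Step 11
Reactants: 16 (6S)-6-{[(4-methoxybenzyl)oxy]methyl}-4-methyl-5,6-dihydro-2H-pyran-2-one
Product: 17 (2Z,5S)-6-[(4-methoxybenzyl)oxy]-3-methylhex-2-ene-1,5-diol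
Conditions: iBu2AlH (excess), CH2Cl2, −78 → 0 °C
Reagents that add atoms: none
Why: Exhaustive 1,2-hydride reduction of the unsaturated lactone through its lactol gives the Z-ene-1,5-diol with C11 at the alcohol level.

Step 12
Reactants: 17 (2Z,5S)-6-[(4-methoxybenzyl)oxy]-3-methylhex-2-ene-1,5-diol
Product: 20 (2S,4Z)-1-[(4-methoxybenzyl)oxy]-4-methyl-6-(phenylsulfonyl)hex-4-en-2-ol, via allylic mesylate 18 (not isolated), via allylic chloride 19 (not isolated)
Conditions: MsCl, 2,4,6-collidine, LiCl, DMF, 0 °C; then PhSO2Na, Bu4NI (cat.), rt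
Reagents that add atoms: sodium benzenesulfinate, [Na+].[O-]S(=O)c1ccccc1
Why: The primary allylic hydroxyl is sulfonylated faster than the hindered secondary one and exchanged in situ for chloride (allylic chlorination with MsCl/LiCl), which the soft sulfinate displaces through sulfur by SN2 without allylic shift; excess chloride and sulfinate should outrun attack by the internal hydroxyl.

Step 13
Reactants: 20 (2S,4Z)-1-[(4-methoxybenzyl)oxy]-4-methyl-6-(phenylsulfonyl)hex-4-en-2-ol; 10 (2Z,5R)-1-bromo-2,6-dimethyl-5-[(phenylsulfanyl)methyl]-6-(triethylsilyloxy)hept-2-ene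
Product: 21 (2S,4Z,8Z,11R)-1-[(4-methoxybenzyl)oxy]-4,8,12-trimethyl-6-(phenylsulfonyl)-11-[(phenylsulfanyl)methyl]-12-(triethylsilyloxy)trideca-4,8-dien-2-ol (both epimers at the sulfonyl carbon C11)
Conditions: n-BuLi (2.05 equiv), THF–DMPU, −78 °C; then 10, −78 → −40 °C
Reagents that add atoms: none
Why: Biellmann-type coupling: the second equivalent of base forms the allylic α-sulfonyl carbanion at C11, which alkylates the primary allylic bromide at its α-carbon (SN2) and joins C10–C11 with both Z-olefins intact; the lithium alkoxide at C1 is a much poorer nucleophile at −78 °C and the sulfide in 10 has no acidic site.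

Step 14
Reactants: 21 coupled C11 sulfone with C5 phenylsulfanyl group
Product: 22 (2S,4Z,8Z,11R)-1-[(4-methoxybenzyl)oxy]-4,8,12-trimethyl-6-(phenylsulfonyl)-11-[(phenylsulfonyl)methyl]-12-(triethylsilyloxy)trideca-4,8-dien-2-ol
Conditions: (NH4)6Mo7O24·4H2O (cat.), 30% H2O2, EtOH, 0 °C → rt
Reagents that add atoms: hydrogen peroxide, OO
Why: Molybdate-catalysed peroxide oxidation converts the sulfide into the sulfone chemoselectively over trisubstituted olefins; it is done only now, when no allylic halide remains that a C5 carbanion could attack.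

Step 15
Reactants: 22 bis-sulfone (allylic sulfone at C11 and alkyl sulfone at C5)
Product: 23 (2S,4Z,8Z,11R)-1-[(4-methoxybenzyl)oxy]-4,8,12-trimethyl-11-[(phenylsulfonyl)methyl]-12-(triethylsilyloxy)trideca-4,8-dien-2-ol
Conditions: Pd(dppp)Cl2 (cat.), LiBHEt3, THF, 0 °C
Reagents that add atoms: none
Why: Palladium-catalysed hydride reduction of the allylic sulfone: zerovalent palladium ionises the C11–S bond to a π-allyl complex and hydride is delivered to the less substituted terminus C11, so C12=C13 keeps its position and Z geometry; the C5 alkyl sulfone is not an allylic leaving group and stays.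

Step 16
Reactants: 23 homoallylic alcohol with 8Z and 12Z olefins
Product: 24 (12S,13R)-12,13-epoxide of 23, that is (2S)-1-[(4-methoxybenzyl)oxy]-3-[(2R,3S)-3-{(3Z,6R)-3,7-dimethyl-6-[(phenylsulfonyl)methyl]-7-(triethylsilyloxy)oct-3-en-1-yl}-2-methyloxiran-2-yl]propan-2-ol
Conditions: VO(acac)2 (cat.), t-BuOOH, CH2Cl2, 0 °C → rt
Reagents that add atoms: tert-butyl hydroperoxide, CC(C)(C)OO
Why: Hydroxyl-directed epoxidation: the vanadate ester of the C1 alcohol delivers oxygen to the only homoallylic olefin (C12=C13) through a chair-like transition state with the CH2OPMB group equatorial and away from the C13 methyl, which should give the 1,3-syn epoxy alcohol, i.e. the cis (12S,13R) epoxide from the (1S) carbinol; C8=C9 is out of reach and the silylated C15 oxygen cannot direct.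

Step 17
Reactants: 24 epoxy alcohol
Product: 25 C1 tert-butyldimethylsilyl ether of 24
Conditions: t-BuMe2SiCl, imidazole, DMF, rt
Reagents that add atoms: tert-butyldimethylsilyl chloride, CC(C)(C)[Si](C)(C)Cl
Why: Standard silylation of the secondary alcohol under non-acidic conditions that leave the epoxide alone.

Step 18
Reactants: 25 C1 silyl ether with C2 4-methoxybenzyl ether
Product: 26 C2 primary alcohol (1S,6R,12S,13R,8Z) with C1 OTBS, 12,13-epoxide, C5 phenylsulfonyl and C15 OTES
Conditions: DDQ, CH2Cl2–pH 7 buffer, 0 °C
Reagents that add atoms: none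
Why: Oxidative cleavage of the 4-methoxybenzyl ether by DDQ (hydride abstraction, then hydrolysis of the oxocarbenium ion) in buffered medium is orthogonal to both silyl ethers, the epoxide and the sulfone.

Step 19
Reactants: 26 C2 primary alcohol; 27 ethyl 2-(triphenyl-λ5-phosphanylidene)propanoate
Product: 29 ethyl (2E)-enoate in which C2=C3(CH3)–C4O2Et is attached to C1 (1S,6R,12S,13R,2E,8Z), via C2 aldehyde 28 (not isolated)
Conditions: Dess–Martin periodinane, NaHCO3, CH2Cl2, 0 °C → rt; then 27, rt → 40 °C
Reagents that add atoms: none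
Why: Dess–Martin oxidation gives the α-silyloxy aldehyde, trapped in the same flask by the stabilised ylide (Wittig reaction); the disubstituted stabilised ylide gives the E-trisubstituted enoate (C1 trans to C4) and the neutral conditions protect C1 from epimerisation.

Step 20
Reactants: 29 ethyl (2E)-enoate
Product: 30 C4 allylic alcohol (1S,6R,12S,13R,2E,8Z)
Conditions: iBu2AlH, CH2Cl2, −78 °C
Reagents that add atoms: none
Why: 1,2-Reduction of the enoate by the aluminium hydride at −78 °C gives the E-allylic alcohol; epoxide and sulfone are inert at this temperature.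

Step 21
Reactants: 30 C4 allylic alcohol
Product: 32 acyclic C4 allylic bromide and C5 phenyl sulfone with 12,13-epoxide and C1 OTBS and C15 OTES (1S,6R,12S,13R,2E,8Z), via allylic mesylate 31 (not isolated)
Conditions: MsCl, Et3N, THF, −40 °C; then LiBr, 0 °C
Reagents that add atoms: lithium bromide, [Li+].[Br-]
Why: Mesylation then SN2 displacement by bromide at primary allylic C4, a sequence compatible with trisubstituted epoxides; no allylic shift because C2 is shielded by the adjacent silyloxy carbon.

Step 22
Reactants: 32 acyclic C4 allylic bromide and C5 phenyl sulfone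
Product: 33 macrocyclic C5 phenyl sulfone (both C5 epimers; 1S,6R,12S,13R,2E,8Z) with C1 OTBS and C15 OTES
Conditions: KN(SiMe3)2 (1.2 equiv), THF, syringe-pump addition of 32 (final 0.002 M), −40 → 0 °C
Reagents that add atoms: none
Why: KN(SiMe3)2 removes a C5 proton α to the sulfone, the most acidic site in 32, and the potassium α-sulfonyl carbanion displaces bromide at the primary allylic carbon C4 by SN2, forming C4–C5. The closest known reaction type is the macrocyclisation of sulfone-stabilised carbanions onto allylic halides used for 14-membered terpenoid carbocycles. The 14-membered ring closes in the exo-tet mode, the leaving group lying outside the new ring. The only new stereocentre is C5, formed as both epimers without need for control because the sulfonyl group is removed in step 23; C1, C6, C12 and C13 are spectators. The step needs attack at C4 and not at C2 (SN2′), which the substrate secures because C2 is flanked by the C3 methyl and the silyloxy-bearing C1 and attack there would give a more congested 12-membered ring. It needs ring closure and not dimerisation, which slow addition at high dilution secures. It needs the bromide to react and not the epoxide, which the far higher electrophilicity of a primary allylic bromide secures; no β-elimination is open to the carbanion because C6 carries no leaving group and the C15 oxygen is one carbon further away.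

Step 23
Reactants: 33 macrocyclic C5 phenyl sulfone
Product: 34 macrocycle (1S,6R,12S,13R,2E,8Z) with C1 OTBS and C15 OTES
Conditions: 6% Na(Hg), Na2HPO4, MeOH–THF, −20 °C
Reagents that add atoms: none
Why: Reductive desulfonylation by electron transfer from the amalgam in phosphate-buffered methanol cleaves the C5–S bond and protonates the carbanion; C5 is not allylic, so no olefin can migrate, and the buffer keeps methoxide away from the epoxide.

Step 24
Reactants: 34 bis-silyl ether macrocycle
Product: 35 (1S,6R,12S,13R,2E,8Z)-12,13-epoxy-6-(2-hydroxypropan-2-yl)-3,9,13-trimethylcyclotetradeca-2,8-dien-1-ol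
Conditions: Bu4NF, THF, rt → 40 °C
Reagents that add atoms: none
Why: Fluoride cleaves both silyl ethers through Si–F bond formation, the tertiary triethylsilyl ether needing gentle warming; the alkoxides formed are not placed for a favourable epoxide opening.

Step 25
Reactants: 35 macrocyclic diol
Product: 36 target, (1S,6R,12S,13R,2E,8Z)-12,13-epoxy-6-(2-hydroxypropan-2-yl)-3,9,13-trimethylcyclotetradeca-2,8-dien-1-yl acetate
Conditions: Ac2O, pyridine, DMAP (cat.), CH2Cl2, 0 °C
Reagents that add atoms: acetic anhydride, CC(=O)OC(C)=O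
Why: Acylation with acetic anhydride and catalytic DMAP at 0 °C acetylates the secondary allylic hydroxyl at C1 while the tertiary C15 hydroxyl is too hindered to react, giving the target with all four stereocentres unchanged.

## Compound list

1 | (S)-(+)-carvone | CC1=CC[C@@H](CC1=O)C(C)=C | starting material
2 | (5S)-5-(2-hydroxypropan-2-yl)-2-methylcyclohex-2-en-1-one | CC1=CC[C@@H](CC1=O)C(C)(C)O | intermediate
3 | (5S)-2-methyl-5-[2-(triethylsilyloxy)propan-2-yl]cyclohex-2-en-1-one | CC1=CC[C@@H](CC1=O)C(C)(C)O[Si](CC)(CC)CC | intermediate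
4 | (5S)-6-hydroxy-2-methyl-5-[2-(triethylsilyloxy)propan-2-yl]cyclohex-2-en-1-one (C6 epimers) | CC1=CC[C@@H](C(O)C1=O)C(C)(C)O[Si](CC)(CC)CC | intermediate
5 | methyl (2Z,5R)-5-formyl-2,6-dimethyl-6-(triethylsilyloxy)hept-2-enoate (not isolated) | COC(=O)/C(C)=C\C[C@@H](C=O)C(C)(C)O[Si](CC)(CC)CC | intermediate
6 | methyl (2Z,5S)-5-(hydroxymethyl)-2,6-dimethyl-6-(triethylsilyloxy)hept-2-enoate | COC(=O)/C(C)=C\C[C@@H](CO)C(C)(C)O[Si](CC)(CC)CC | intermediate
7 | methyl (2Z,5R)-2,6-dimethyl-5-[(phenylsulfanyl)methyl]-6-(triethylsilyloxy)hept-2-enoate | COC(=O)/C(C)=C\C[C@@H](CSc1ccccc1)C(C)(C)O[Si](CC)(CC)CC | intermediate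
8 | (2Z,5R)-2,6-dimethyl-5-[(phenylsulfanyl)methyl]-6-(triethylsilyloxy)hept-2-en-1-ol | OC/C(C)=C\C[C@@H](CSc1ccccc1)C(C)(C)O[Si](CC)(CC)CC | intermediate
9 | methanesulfonate of 8 (not isolated) | CS(=O)(=O)OC/C(C)=C\C[C@@H](CSc1ccccc1)C(C)(C)O[Si](CC)(CC)CC | intermediate
10 | (2Z,5R)-1-bromo-2,6-dimethyl-5-[(phenylsulfanyl)methyl]-6-(triethylsilyloxy)hept-2-ene | BrC/C(C)=C\C[C@@H](CSc1ccccc1)C(C)(C)O[Si](CC)(CC)CC | intermediate
11 | (R)-glycidol | OC[C@@H]1CO1 | starting material
12 | (2S)-2-{[(4-methoxybenzyl)oxy]methyl}oxirane | COc1ccc(COC[C@@H]2CO2)cc1 | intermediate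
13 | ethyl propiolate | CCOC(=O)C#C | starting material
14 | ethyl (5S)-5-hydroxy-6-[(4-methoxybenzyl)oxy]hex-2-ynoate | CCOC(=O)C#CC[C@H](O)COCc1ccc(OC)cc1 | intermediate
15 | ethyl (2Z,5S)-5-hydroxy-6-[(4-methoxybenzyl)oxy]-3-methylhex-2-enoate (not isolated) | CCOC(=O)/C=C(/C)C[C@H](O)COCc1ccc(OC)cc1 | intermediate
16 | (6S)-6-{[(4-methoxybenzyl)oxy]methyl}-4-methyl-5,6-dihydro-2H-pyran-2-one | CC1=CC(=O)O[C@H](COCc2ccc(OC)cc2)C1 | intermediate
17 | (2Z,5S)-6-[(4-methoxybenzyl)oxy]-3-methylhex-2-ene-1,5-diol | OC/C=C(/C)C[C@H](O)COCc1ccc(OC)cc1 | intermediate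
18 | (2Z,5S)-5-hydroxy-6-[(4-methoxybenzyl)oxy]-3-methylhex-2-en-1-yl methanesulfonate (not isolated) | CS(=O)(=O)OC/C=C(/C)C[C@H](O)COCc1ccc(OC)cc1 | intermediate
19 | (2S,4Z)-6-chloro-1-[(4-methoxybenzyl)oxy]-4-methylhex-4-en-2-ol (not isolated) | ClC/C=C(/C)C[C@H](O)COCc1ccc(OC)cc1 | intermediate
20 | (2S,4Z)-1-[(4-methoxybenzyl)oxy]-4-methyl-6-(phenylsulfonyl)hex-4-en-2-ol | O=S(=O)(c1ccccc1)C/C=C(/C)C[C@H](O)COCc1ccc(OC)cc1 | intermediate
21 | (2S,4Z,8Z,11R)-1-[(4-methoxybenzyl)oxy]-4,8,12-trimethyl-6-(phenylsulfonyl)-11-[(phenylsulfanyl)methyl]-12-(triethylsilyloxy)trideca-4,8-dien-2-ol (epimers at the sulfonyl carbon) | COc1ccc(COC[C@@H](O)C/C(C)=C\C(S(=O)(=O)c2ccccc2)C/C(C)=C\C[C@@H](CSc2ccccc2)C(C)(C)O[Si](CC)(CC)CC)cc1 | intermediate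
22 | (2S,4Z,8Z,11R)-1-[(4-methoxybenzyl)oxy]-4,8,12-trimethyl-6-(phenylsulfonyl)-11-[(phenylsulfonyl)methyl]-12-(triethylsilyloxy)trideca-4,8-dien-2-ol | COc1ccc(COC[C@@H](O)C/C(C)=C\C(S(=O)(=O)c2ccccc2)C/C(C)=C\C[C@@H](CS(=O)(=O)c2ccccc2)C(C)(C)O[Si](CC)(CC)CC)cc1 | intermediate
23 | (2S,4Z,8Z,11R)-1-[(4-methoxybenzyl)oxy]-4,8,12-trimethyl-11-[(phenylsulfonyl)methyl]-12-(triethylsilyloxy)trideca-4,8-dien-2-ol | COc1ccc(COC[C@@H](O)C/C(C)=C\CC/C(C)=C\C[C@@H](CS(=O)(=O)c2ccccc2)C(C)(C)O[Si](CC)(CC)CC)cc1 | intermediate
24 | (2S)-1-[(4-methoxybenzyl)oxy]-3-[(2R,3S)-3-{(3Z,6R)-3,7-dimethyl-6-[(phenylsulfonyl)methyl]-7-(triethylsilyloxy)oct-3-en-1-yl}-2-methyloxiran-2-yl]propan-2-ol | COc1ccc(COC[C@@H](O)C[C@@]2(C)O[C@H]2CC/C(C)=C\C[C@@H](CS(=O)(=O)c3ccccc3)C(C)(C)O[Si](CC)(CC)CC)cc1 | intermediate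
25 | C1 tert-butyldimethylsilyl ether of 24 | COc1ccc(COC[C@@H](O[Si](C)(C)C(C)(C)C)C[C@@]2(C)O[C@H]2CC/C(C)=C\C[C@@H](CS(=O)(=O)c3ccccc3)C(C)(C)O[Si](CC)(CC)CC)cc1 | intermediate
26 | C2 primary alcohol (1S,6R,12S,13R,8Z): C1 OTBS, 12,13-epoxide, C5 phenylsulfonyl, C15 OTES | OC[C@@H](O[Si](C)(C)C(C)(C)C)C[C@@]1(C)O[C@H]1CC/C(C)=C\C[C@@H](CS(=O)(=O)c2ccccc2)C(C)(C)O[Si](CC)(CC)CC | intermediate
27 | ethyl 2-(triphenyl-λ5-phosphanylidene)propanoate | CCOC(=O)C(C)=P(c1ccccc1)(c1ccccc1)c1ccccc1 | starting material
28 | C2 aldehyde from 26 (not isolated) | O=C[C@@H](O[Si](C)(C)C(C)(C)C)C[C@@]1(C)O[C@H]1CC/C(C)=C\C[C@@H](CS(=O)(=O)c2ccccc2)C(C)(C)O[Si](CC)(CC)CC | intermediate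
29 | ethyl (2E)-enoate, C4 ester (1S,6R,12S,13R,2E,8Z) | CCOC(=O)/C(C)=C/[C@@H](O[Si](C)(C)C(C)(C)C)C[C@@]1(C)O[C@H]1CC/C(C)=C\C[C@@H](CS(=O)(=O)c2ccccc2)C(C)(C)O[Si](CC)(CC)CC | intermediate
30 | C4 allylic alcohol (1S,6R,12S,13R,2E,8Z) | OC/C(C)=C/[C@@H](O[Si](C)(C)C(C)(C)C)C[C@@]1(C)O[C@H]1CC/C(C)=C\C[C@@H](CS(=O)(=O)c2ccccc2)C(C)(C)O[Si](CC)(CC)CC | intermediate
31 | C4 allylic mesylate (not isolated) | CS(=O)(=O)OC/C(C)=C/[C@@H](O[Si](C)(C)C(C)(C)C)C[C@@]1(C)O[C@H]1CC/C(C)=C\C[C@@H](CS(=O)(=O)c2ccccc2)C(C)(C)O[Si](CC)(CC)CC | intermediate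
32 | acyclic C4 allylic bromide / C5 phenyl sulfone, 12,13-epoxide, C1 OTBS, C15 OTES (1S,6R,12S,13R,2E,8Z) | O=S(=O)(c1ccccc1)C[C@@H](C(C)(C)O[Si](CC)(CC)CC)C/C=C(/C)CC[C@@H]2O[C@]2(C)C[C@H](O[Si](C)(C)C(C)(C)C)/C=C(\C)CBr | intermediate
33 | macrocyclic C5 phenyl sulfone (C5 epimers), C1 OTBS, C15 OTES | CC(C)(C)[Si](C)(C)O[C@@H]1/C=C(\C)CC(S(=O)(=O)c3ccccc3)[C@@H](C(C)(C)O[Si](CC)(CC)CC)C/C=C(/C)CC[C@@H]2O[C@]2(C)C1 | intermediate
34 | macrocycle with C1 OTBS and C15 OTES (1S,6R,12S,13R,2E,8Z) | CC(C)(C)[Si](C)(C)O[C@@H]1/C=C(\C)CC[C@@H](C(C)(C)O[Si](CC)(CC)CC)C/C=C(/C)CC[C@@H]2O[C@]2(C)C1 | intermediate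
35 | (1S,6R,12S,13R,2E,8Z)-12,13-epoxy-6-(2-hydroxypropan-2-yl)-3,9,13-trimethylcyclotetradeca-2,8-dien-1-ol | O[C@@H]1/C=C(\C)CC[C@@H](C(C)(C)O)C/C=C(/C)CC[C@@H]2O[C@]2(C)C1 | intermediate
36 | (1S,6R,12S,13R,2E,8Z)-12,13-epoxy-6-(2-hydroxypropan-2-yl)-3,9,13-trimethylcyclotetradeca-2,8-dien-1-yl acetate | CC(=O)O[C@@H]1/C=C(\C)CC[C@@H](C(C)(C)O)C/C=C(/C)CC[C@@H]2O[C@]2(C)C1 | target

## Step count and least certain steps

Total: 25 steps (operations run in one flask counted once). Longest linear sequence: 20 steps (steps 1–7 and 13–25) from 1; the branch from 11 is 5 steps (8–12).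

**Step 22 (key step).** Most likely failure: intermolecular alkylation outrunning ring closure, or base-induced loss of HBr from the allylic bromide, because the carbanion sits next to the branched C6 and closes a 14-membered ring slowly. Fallback: make the C4–C5 bond intermolecularly by the same sulfone chemistry and close the ring by olefin metathesis at C2=C3.
- From 25, n-BuLi then 3-bromo-2-methylpropene gives the C5-methallylated sulfone F1.
- DDQ frees the C2 alcohol F2.
- Dess–Martin periodinane gives the aldehyde F3.
- Ph3P=CH2 gives the C2 vinyl compound F4.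
- Ring-closing metathesis with second-generation Grubbs catalyst in dilute toluene, with loss of ethene, should give 33 where the route is rejoined; the E-isomer would have to be separated from any Z-isomer.

**Step 16.** Most likely failure: poor facial selectivity, if chelation of vanadium by the neighbouring ether oxygen blurs the difference between the two chair arrangements. Fallback: move from substrate control to catalyst control, running the epoxidation of 23 with VO(OiPr)3 and a chiral C2-symmetric bis-hydroxamic acid ligand with cumene hydroperoxide, the ligand enantiomer chosen to reinforce the substrate bias. This goes from 23 to 24 directly and makes no new compound.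

**Step 15.** Most likely failure: partial loss of the Z geometry or hydride delivery to C13 through equilibration of the π-allyl complex, and capture of that complex by the C1 alkoxide. Fallback: join the fragments by a B-alkyl Suzuki coupling at C11–C12, which needs no allylic sulfone.
- From 8, molybdate/H2O2 gives the sulfone alcohol F5, MnO2 the Z-enal F6 and Ph3P=CH2 the diene F7.
- From 12, LiC≡CH·H2NCH2CH2NH2 gives the homopropargylic alcohol F8.
- Negishi carboalumination with chelation-driven isomerisation (AlMe3, Cp2ZrCl2, heat; then I2) gives the Z-alkenyl iodide F9.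
- 9-BBN adds to the terminal vinyl group of F7 to give the borane F10.
- Coupling of F10 with F9 (Pd(dppf)Cl2, AsPh3, Cs2CO3, DMF–H2O) gives 23, where the route is rejoined.

**Step 13.** Most likely failure: incomplete formation of the dianion, or O-alkylation and proton exchange through the C1 alkoxide, lowering conversion. Fallback: react a monoanion. From 20, Et3SiCl/imidazole gives the C1 triethylsilyl ether F11; one equivalent of n-BuLi then 10 gives the coupled silyl ether F12; PPTS in methanol removes the secondary silyl group and returns 21.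

## Further compounds

F1 | step 22 | C5-methallylated sulfone from 25 (C5 epimers) | COc1ccc(COC[C@@H](O[Si](C)(C)C(C)(C)C)C[C@@]2(C)O[C@H]2CC/C(C)=C\C[C@@H](C(CC(C)=C)S(=O)(=O)c3ccccc3)C(C)(C)O[Si](CC)(CC)CC)cc1
F2 | step 22 | C2 primary alcohol from F1 | OC[C@@H](O[Si](C)(C)C(C)(C)C)C[C@@]1(C)O[C@H]1CC/C(C)=C\C[C@@H](C(CC(C)=C)S(=O)(=O)c2ccccc2)C(C)(C)O[Si](CC)(CC)CC
F3 | step 22 | C2 aldehyde from F2 | O=C[C@@H](O[Si](C)(C)C(C)(C)C)C[C@@]1(C)O[C@H]1CC/C(C)=C\C[C@@H](C(CC(C)=C)S(=O)(=O)c2ccccc2)C(C)(C)O[Si](CC)(CC)CC
F4 | step 22 | metathesis precursor with C1 vinyl and C4 isopropenyl termini | C=C[C@@H](O[Si](C)(C)C(C)(C)C)C[C@@]1(C)O[C@H]1CC/C(C)=C\C[C@@H](C(CC(C)=C)S(=O)(=O)c2ccccc2)C(C)(C)O[Si](CC)(CC)CC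
F0 | step 16 | none | none
F5 | step 15 | (2Z,5R)-2,6-dimethyl-5-[(phenylsulfonyl)methyl]-6-(triethylsilyloxy)hept-2-en-1-ol | OC/C(C)=C\C[C@@H](CS(=O)(=O)c1ccccc1)C(C)(C)O[Si](CC)(CC)CC
F6 | step 15 | (2Z,5R)-2,6-dimethyl-5-[(phenylsulfonyl)methyl]-6-(triethylsilyloxy)hept-2-enal | O=C/C(C)=C\C[C@@H](CS(=O)(=O)c1ccccc1)C(C)(C)O[Si](CC)(CC)CC
F7 | step 15 | (3Z,6R)-3,7-dimethyl-6-[(phenylsulfonyl)methyl]-7-(triethylsilyloxy)octa-1,3-diene | C=C/C(C)=C\C[C@@H](CS(=O)(=O)c1ccccc1)C(C)(C)O[Si](CC)(CC)CC
F8 | step 15 | (2S)-1-[(4-methoxybenzyl)oxy]pent-4-yn-2-ol | C#CC[C@H](O)COCc1ccc(OC)cc1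
F9 | step 15 | (2S,4Z)-5-iodo-1-[(4-methoxybenzyl)oxy]-4-methylpent-4-en-2-ol | I/C=C(/C)C[C@H](O)COCc1ccc(OC)cc1
F10 | step 15 | B-alkyl-9-borabicyclo[3.3.1]nonane from F7 (boron on C11) | B1(CC/C(C)=C\C[C@@H](CS(=O)(=O)c2ccccc2)C(C)(C)O[Si](CC)(CC)CC)C2CCCC1CCC2
F11 | step 13 | C1 triethylsilyl ether of 20 | O=S(=O)(c1ccccc1)C/C=C(/C)C[C@H](O[Si](CC)(CC)CC)COCc1ccc(OC)cc1
F12 | step 13 | C1 triethylsilyl ether of 21 | COc1ccc(COC[C@@H](O[Si](CC)(CC)CC)C/C(C)=C\C(S(=O)(=O)c2ccccc2)C/C(C)=C\C[C@@H](CSc2ccccc2)C(C)(C)O[Si](CC)(CC)CC)cc1
A1 | alternative 1 | 14-membered cycloalkyne (C2≡C3) with C1 4-methoxybenzyl ether, C15 triethylsilyl ether and 8Z,12Z olefins | COc1ccc(CO[C@@H]2C#CCC[C@@H](C(C)(C)O[Si](CC)(CC)CC)C/C=C(/C)CC/C=C(/C)C2)cc1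
A2 | alternative 1 | acyclic diyne with methyl-capped alkynes on C1 and C4 | CC#C[C@@H](OCc1ccc(OC)cc1)C/C(C)=C\CC/C(C)=C\C[C@@H](CCC#CC)C(C)(C)O[Si](CC)(CC)CC
A3 | alternative 2 | bis(triethylsilyl) ether of the deacetylated target macrocycle | CC[Si](CC)(CC)O[C@@H]1/C=C(\C)CC[C@@H](C(C)(C)O[Si](CC)(CC)CC)C/C=C(/C)CC[C@@H]2O[C@]2(C)C1
A4 | alternative 2 | acyclic precursor with C4=C5 vinyl group and (E)-alkenyl iodide at C3 | C=C[C@@H](C(C)(C)O[Si](CC)(CC)CC)C/C=C(/C)CC[C@@H]1O[C@]1(C)C[C@H](O[Si](CC)(CC)CC)/C=C(\C)I
A5 | alternative 3 | macrocyclic Z,Z-dienyl propargylic alcohol (C1 epimers) | OC1C#CCC[C@@H](C(C)(C)O[Si](CC)(CC)CC)C/C=C(/C)CC/C=C(/C)C1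
A6 | alternative 3 | acyclic ynal with trimethylsilyl on C12 and exocyclic methylene on C13 | O=CC#CCC[C@@H](C(C)(C)O[Si](CC)(CC)CC)C/C=C(/C)CCC([Si](C)(C)C)C(C)=C
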